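**Plan**

- Atom labels: benzene ring C1 (bearing the sulfated CH2 carbon C7), C2 (Br), C3 (OH), C4 (OSO3H), C5 (Br), C6 (Br). The retrosynthesis first cuts the two S–O bonds at O7 and O4, takes C7–O back to a methyl group, C5–Br back to C–H and C2–Br back to a carboxyl placeholder, and finally cuts the ring bonds C4–C5 and C1–C2.
- Enabling feature: C2–C3–C4 is a 4-alkoxy-β-ketoester in disguise (C3 the ketone carbon, oxygen on C4, the ester carbon on C2 where bromine will stand). C5–C6–C1–C7 is an α-bromo-β-alkoxy enone (Br on C6, C1 the ketone carbon, C7 its methyl).
- Forward: the bis(silyl enol ether) of methyl 4-methoxyacetoacetate and 3-bromo-4-methoxybut-3-en-2-one close the only ring under TiCl4 (C4–C5, then C1–C2). Then follow saponification, brominative decarboxylation at C2 with bromination at C5, O3 triflation, C7 bromination, O4 demethylation with hydrolysis at C7, double sulfation and triflate removal.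
- The ring construction delivers O3 as a free phenol and O4 as a methyl ether; this difference is kept to the end (O3 as triflate) and decides which phenol is sulfated.
- Stereochemistry: the target has no stereocentre and no stereogenic double bond; the enol ether geometries of the building blocks vanish on aromatisation.

Key step: step 4

Remark: the enol ether double bonds of the silylated intermediates are drawn in one geometry for definiteness; isomer mixtures would serve equally, because this geometry is lost when the ring aromatises.
Remark: the target is drawn as the free bis(hydrogen sulfate); such acids promote their own hydrolysis, so the disodium salt stage is taken as the storable form and the acid form is generated cold in the last operation.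

**Route**

Step 1
Reactants: 1 methyl 4-methoxy-3-oxobutanoate (methyl 4-methoxyacetoacetate); 2 chlorotrimethylsilane
Product: 3 methyl (Z)-4-methoxy-3-(trimethylsilyloxy)but-2-enoate
Conditions: Me3SiCl, Et3N, toluene, 20 °C
Reagents that add atoms: chlorotrimethylsilane (compound 2), C[Si](C)(C)Cl
Why: Et3N removes the doubly activated C2 proton of the β-ketoester and the enolate is trapped on oxygen by the chlorosilane (O-silylation of a 1,3-dicarbonyl compound), the ester being left untouched.

Step 2
Reactants: 3 methyl (Z)-4-methoxy-3-(trimethylsilyloxy)but-2-enoate; 2 chlorotrimethylsilane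
Product: 4 (3Z)-1,4-dimethoxy-1,3-bis(trimethylsilyloxy)buta-1,3-diene
Conditions: LiN(iPr)2, THF, −78 °C; then Me3SiCl, −78 → 20 °C
Reagents that add atoms: chlorotrimethylsilane (compound 2), C[Si](C)(C)Cl
Why: The amide base removes the γ-proton next to the methoxy group of the vinylogous ester and O-silylation of the extended enolate gives the 1,3-bis(silyloxy)diene, the usual second stage in making a masked β-ketoester dianion.

Step 3
Reactants: 5 (E)-4-methoxybut-3-en-2-one
Product: 7 (Z)-3-bromo-4-methoxybut-3-en-2-one, via 3,4-dibromo-4-methoxybutan-2-one 6 (not isolated)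
Conditions: Br2, CH2Cl2, −78 → 0 °C; then Et3N, 0 → 20 °C
Reagents that add atoms: bromine, BrBr
Why: Bromine adds across the electron-rich enol ether double bond and Et3N then removes the acidic α-proton with loss of the β-bromide (bromination–dehydrobromination of a β-alkoxy enone), which restores the push–pull enone with bromine on the α-carbon.

Step 4
Reactants: 4 (3Z)-1,4-dimethoxy-1,3-bis(trimethylsilyloxy)buta-1,3-diene; 7 (Z)-3-bromo-4-methoxybut-3-en-2-one
Product: 9 methyl 3-bromo-6-hydroxy-5-methoxy-2-methylbenzoate, via methyl 6-bromo-4-methoxy-3,7-dioxooct-5-enoate 8 (not isolated)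
Conditions: TiCl4, CH2Cl2, −78 → 20 °C; aq. HCl work-up
Reagents that add atoms: none
Why: TiCl4 binds the carbonyl oxygen of 7 and the terminal carbon of diene 4 (the future C4) adds to the β-carbon (the future C5) in a vinylogous Mukaiyama–Michael reaction, after which methoxide leaves and the enone is restored in the open-chain adduct 8 (held as its titanium or silyl enolate). The remaining silyl ketene acetal carbon (the future C2) then attacks the TiCl4-activated methyl ketone (the future C1) in an intramolecular Mukaiyama aldol addition, a 6-(enolexo)-exo-trig closure that forms the only ring. Loss of water and tautomerisation of the β-ketoester unit give the salicylate, with aromatisation as the driving force. The closest known reaction type is the TiCl4-mediated formal [3+3] cyclocondensation of 1,3-bis(silyloxy)-1,3-dienes with 3-alkoxy-2-en-1-ones, 2-halogenated ones included. No stereocentre is formed; the step needs the terminus to bond to the β-carbon and the central carbon to the ketone, which is secured because the diene terminus is its most nucleophilic position and the β-carbon of the titanium-bound push–pull enone is its most electrophilic one, while the ketone is then reached only intramolecularly. The α-bromine is a spectator that ends at C6, and the methoxy group of the diene ends at C4 next to the free C3 hydroxyl, so the two phenolic oxygens leave this step already differentiated.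

Step 5
Reactants: 9 methyl 3-bromo-6-hydroxy-5-methoxy-2-methylbenzoate
Product: 10 3-bromo-6-hydroxy-5-methoxy-2-methylbenzoic acid
Conditions: KOH, MeOH/H2O, 80 °C; then aq. HCl
Reagents that add atoms: potassium hydroxide, [K+].[OH-]
Why: Saponification by hydroxide attack at the ester carbonyl, with heating to overcome the shielding by the two ortho substituents; the aryl bromide and the aryl methyl ether of the electron-rich phenoxide are inert to aqueous base.

Step 6
Reactants: 10 3-bromo-6-hydroxy-5-methoxy-2-methylbenzoic acid
Product: 12 2,4,5-tribromo-6-methoxy-3-methylphenol, via 2,4-dibromo-6-methoxy-3-methylphenol 11 (not isolated)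
Conditions: Br2 (2.2 equiv), NaOAc, AcOH/H2O, 20 → 50 °C
Reagents that add atoms: bromine, BrBr
Why: The free C3 hydroxyl directs bromine to the ipso carbon C2, whose dienone intermediate rearomatises by loss of CO2 (brominative decarboxylation of a salicylic acid), and the second equivalent substitutes the only remaining ring hydrogen at C5, ortho to the methoxy group (electrophilic aromatic bromination).

Step 7
Reactants: 12 2,4,5-tribromo-6-methoxy-3-methylphenol
Product: 13 2,4,5-tribromo-6-methoxy-3-methylphenyl trifluoromethanesulfonate
Conditions: Tf2O, pyridine, CH2Cl2, 0 °C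
Reagents that add atoms: trifluoromethanesulfonic anhydride, O=S(=O)(OS(=O)(=O)C(F)(F)F)C(F)(F)F
Why: O-Triflation of a phenol, chosen because the sulfonate withstands BBr3 and radical bromination, cannot migrate to the neighbouring oxygen (sulfonyl transfer needs an in-line geometry that a five-membered transition state cannot reach) and is later cleaved by hydroxide.

Step 8
Reactants: 13 2,4,5-tribromo-6-methoxy-3-methylphenyl trifluoromethanesulfonate
Product: 14 2,4,5-tribromo-3-(bromomethyl)-6-methoxyphenyl trifluoromethanesulfonate
Conditions: NBS, AIBN (cat.), PhCF3, 80 °C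
Reagents that add atoms: N-bromosuccinimide, O=C1CCC(=O)N1Br
Why: Wohl–Ziegler bromination, in which the fully substituted ring leaves the benzylic hydrogens of C7 as the only reactive C–H bonds and the two ortho bromines slow a second bromination.

Step 9
Reactants: 14 2,4,5-tribromo-3-(bromomethyl)-6-methoxyphenyl trifluoromethanesulfonate
Product: 16 2,4,5-tribromo-6-hydroxy-3-(hydroxymethyl)phenyl trifluoromethanesulfonate, via 2,4,5-tribromo-3-(bromomethyl)-6-hydroxyphenyl trifluoromethanesulfonate 15 (not isolated)
Conditions: BBr3, CH2Cl2, −78 → 20 °C; H2O quench; then acetone/H2O, NaHCO3, 40 °C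
Reagents that add atoms: water, O
Why: BBr3 cleaves the aryl methyl ether (boron complexation, then SN2 attack of bromide on the methyl group) while triflate and benzylic bromide persist, and the freed para-hydroxybenzyl bromide then solvolyses in buffered aqueous acetone through a para-quinone methide that adds water.

Step 10
Reactants: 16 2,4,5-tribromo-6-hydroxy-3-(hydroxymethyl)phenyl trifluoromethanesulfonate
Product: 17 disodium 2,3,6-tribromo-4-(sulfonatooxy)-5-(trifluoromethylsulfonyloxy)benzyl sulfate
Conditions: SO3·pyridine (6 equiv), pyridine, 20 → 40 °C; then aq. NaHCO3; reversed-phase (C18) chromatography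
Reagents that add atoms: sulfur trioxide–pyridine complex, O=S(=O)([O-])[n+]1ccccc1; sodium hydrogen carbonate, [Na+].OC([O-])=O
Why: O-Sulfation by transfer of SO3 from its pyridine complex to the phenolate oxygen O4 and to the primary benzylic alcohol O7, with O3 blocked as the triflate so that the position of the aryl sulfate is fixed by the protecting group and not by a selectivity between two similar phenols.

Step 11
Reactants: 17 disodium 2,3,6-tribromo-4-(sulfonatooxy)-5-(trifluoromethylsulfonyloxy)benzyl sulfate
Product: 19 2,3,6-tribromo-5-hydroxy-4-(sulfooxy)benzyl hydrogen sulfate (the target), via trisodium 2,3,6-tribromo-5-oxido-4-(sulfonatooxy)benzyl sulfate 18 (not isolated)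
Conditions: 1 M aq. NaOH, 1,4-dioxane, 20 °C; then 1 M HCl, 0 °C; C18 cartridge (0.01 M HCl, then MeCN/H2O); freeze-drying
Reagents that add atoms: none
Why: Hydroxide attacks the sulfur of the electron-poor aryl triflate and releases the stabilised phenoxide (S–O cleavage, a known mild deprotection of aryl triflates), whereas the anionic sulfate monoesters repel hydroxide and are stable to base, and brief cold acidification then gives the acid form.

**Compound list**

1 | methyl 4-methoxy-3-oxobutanoate | COCC(=O)CC(=O)OC | starting material
2 | chlorotrimethylsilane | C[Si](C)(C)Cl | starting material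
3 | methyl (Z)-4-methoxy-3-(trimethylsilyloxy)but-2-enoate | COC/C(O[Si](C)(C)C)=C/C(=O)OC | intermediate
4 | (3Z)-1,4-dimethoxy-1,3-bis(trimethylsilyloxy)buta-1,3-diene (ketene acetal geometry not defined) | CO/C=C(\O[Si](C)(C)C)C=C(OC)O[Si](C)(C)C | intermediate
5 | (E)-4-methoxybut-3-en-2-one | CO/C=C/C(C)=O | starting material
6 | 3,4-dibromo-4-methoxybutan-2-one (racemic mixture of diastereomers) | COC(Br)C(Br)C(C)=O | intermediate (not isolated)
7 | (Z)-3-bromo-4-methoxybut-3-en-2-one | CO/C=C(\Br)C(C)=O | intermediate
8 | methyl 6-bromo-4-methoxy-3,7-dioxooct-5-enoate (racemic, alkene geometry not defined, present as its titanium or silyl enolate) | COC(=O)CC(=O)C(OC)C=C(Br)C(C)=O | intermediate (not isolated)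
9 | methyl 3-bromo-6-hydroxy-5-methoxy-2-methylbenzoate | COC(=O)c1c(C)c(Br)cc(OC)c1O | intermediate
10 | 3-bromo-6-hydroxy-5-methoxy-2-methylbenzoic acid | OC(=O)c1c(C)c(Br)cc(OC)c1O | intermediate
11 | 2,4-dibromo-6-methoxy-3-methylphenol | Cc1c(Br)cc(OC)c(O)c1Br | intermediate (not isolated)
12 | 2,4,5-tribromo-6-methoxy-3-methylphenol | Cc1c(Br)c(Br)c(OC)c(O)c1Br | intermediate
13 | 2,4,5-tribromo-6-methoxy-3-methylphenyl trifluoromethanesulfonate | Cc1c(Br)c(Br)c(OC)c(OS(=O)(=O)C(F)(F)F)c1Br | intermediate
14 | 2,4,5-tribromo-3-(bromomethyl)-6-methoxyphenyl trifluoromethanesulfonate | BrCc1c(Br)c(Br)c(OC)c(OS(=O)(=O)C(F)(F)F)c1Br | intermediate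
15 | 2,4,5-tribromo-3-(bromomethyl)-6-hydroxyphenyl trifluoromethanesulfonate | BrCc1c(Br)c(Br)c(O)c(OS(=O)(=O)C(F)(F)F)c1Br | intermediate (not isolated)
16 | 2,4,5-tribromo-6-hydroxy-3-(hydroxymethyl)phenyl trifluoromethanesulfonate | OCc1c(Br)c(Br)c(O)c(OS(=O)(=O)C(F)(F)F)c1Br | intermediate
17 | disodium 2,3,6-tribromo-4-(sulfonatooxy)-5-(trifluoromethylsulfonyloxy)benzyl sulfate | [Na+].[Na+].[O-]S(=O)(=O)OCc1c(Br)c(Br)c(OS(=O)(=O)[O-])c(OS(=O)(=O)C(F)(F)F)c1Br | intermediate
18 | trisodium 2,3,6-tribromo-5-oxido-4-(sulfonatooxy)benzyl sulfate | [Na+].[Na+].[Na+].[O-]S(=O)(=O)OCc1c(Br)c(Br)c(OS(=O)(=O)[O-])c([O-])c1Br | intermediate (not isolated)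
19 | 2,3,6-tribromo-5-hydroxy-4-(sulfooxy)benzyl hydrogen sulfate | O=S(=O)(O)OCc1c(Br)c(O)c(OS(=O)(=O)O)c(Br)c1Br | target

**Step count**

Total: 11 steps. Longest linear sequence: 10 steps (steps 1, 2 and 4 to 11, from methyl 4-methoxyacetoacetate); step 3 is a one-step branch.

**Steps most likely to fail**

Step 4 (ring-forming cyclocondensation). The sensitive methoxy-substituted diene may be desilylated before it adds to the less reactive α-brominated enone, or its terminus may add to the ketone carbonyl instead of the β-carbon, which would erode the regiochemistry. The fallback sets out from diene 4 and the unbrominated enone 5. Their TiCl4-mediated cyclocondensation in CH2Cl2 (the parent case of the same reaction) should give methyl 2-hydroxy-3-methoxy-6-methylbenzoate F1. NBS in MeCN would then brominate para to the phenolic hydroxyl, the only strongly activated free position and the one that becomes C6, and the route is rejoined at 9. The same two ring bonds are formed; only the origin of the C6 bromine changes from the building block to an electrophilic substitution.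

Step 10 (double sulfation). If O7 is sulfated before O4, the benzylic sulfate may ionise through a para-quinone methide while O4 is still a free phenoxide, and pyridine would capture the cation; the hindered, electron-poor phenol may also be sulfated incompletely. The fallback sets out from 16 and separates the two sulfations by a change of oxidation level at C7. Activated MnO2 in acetone would oxidise the benzylic alcohol to 2,4,5-tribromo-3-formyl-6-hydroxyphenyl trifluoromethanesulfonate F5. Its only hydroxyl, O4, would be sulfated with SO3·pyridine and worked up with NaHCO3 to sodium 2,3,5-tribromo-4-formyl-6-(trifluoromethylsulfonyloxy)phenyl sulfate F6. NaBH4 in MeOH at 0 °C would reduce the aldehyde to sodium 2,3,5-tribromo-4-(hydroxymethyl)-6-(trifluoromethylsulfonyloxy)phenyl sulfate F7, in which the sulfated O4 can no longer drive quinone methide formation. A second sulfation with SO3·pyridine at O7 returns to 17.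

Step 6 (brominative decarboxylation with bromination at C5). Substitution at the hindered C5 may stall, and the excess bromine needed to force it may oxidise the electron-rich free phenol towards quinone-type products. The fallback sets out from 9 and separates the three events. Br2 in AcOH at 50 °C would brominate C5 of the chelated, oxidation-resistant salicylate to methyl 3,4-dibromo-6-hydroxy-5-methoxy-2-methylbenzoate F2. KOH in MeOH/H2O followed by acidification would give 3,4-dibromo-6-hydroxy-5-methoxy-2-methylbenzoic acid F3. Protodecarboxylation (catalytic Ag2CO3 and AcOH in DMSO at 120 °C) would give 3,4-dibromo-2-methoxy-5-methylphenol F4. One equivalent of NBS in MeCN would then brominate the single free position ortho to the hydroxyl, rejoining the route at 12.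

**Further compounds**

F1 | step 4 | methyl 2-hydroxy-3-methoxy-6-methylbenzoate | COC(=O)c1c(C)ccc(OC)c1O
F2 | step 6 | methyl 3,4-dibromo-6-hydroxy-5-methoxy-2-methylbenzoate | COC(=O)c1c(C)c(Br)c(Br)c(OC)c1O
F3 | step 6 | 3,4-dibromo-6-hydroxy-5-methoxy-2-methylbenzoic acid | OC(=O)c1c(C)c(Br)c(Br)c(OC)c1O
F4 | step 6 | 3,4-dibromo-2-methoxy-5-methylphenol | Cc1cc(O)c(OC)c(Br)c1Br
F5 | step 10 | 2,4,5-tribromo-3-formyl-6-hydroxyphenyl trifluoromethanesulfonate | O=Cc1c(Br)c(Br)c(O)c(OS(=O)(=O)C(F)(F)F)c1Br
F6 | step 10 | sodium 2,3,5-tribromo-4-formyl-6-(trifluoromethylsulfonyloxy)phenyl sulfate | [Na+].O=Cc1c(Br)c(Br)c(OS(=O)(=O)[O-])c(OS(=O)(=O)C(F)(F)F)c1Br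
F7 | step 10 | sodium 2,3,5-tribromo-4-(hydroxymethyl)-6-(trifluoromethylsulfonyloxy)phenyl sulfate | [Na+].OCc1c(Br)c(Br)c(OS(=O)(=O)[O-])c(OS(=O)(=O)C(F)(F)F)c1Br
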